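**Strategy.** Everything rests on cutting ring C at O1–C8a and ring A at its C8–O bond. O1 on C8a and the hydroxyl oxygen on C8 occupy adjacent carbons of ring A, with C7–O next door, so a single aryne spanning C8–C8a can deliver both C–O bonds. In step 7 lithium tetramethylpiperidide turns a C8 bromide into that aryne, the tethered primary alkoxide closes ring C at C8a, and the C8 aryllithium left behind is borylated and oxidised to the phenol in the same flask. The precursor is an open 1,2-diarylpropane-1,3-diol assembled by ester aldol from MOM-protected 5-bromovanillin and a ring B arylacetate carrying a benzyl ether; oxidation, dehydrogenation and deprotection complete the isoflavone.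

Key step: step 7

Remark on the design: the ring B phenol is carried as a benzyl ether and not as an acetal, so that the C7 methoxymethyl (MOM) ether is the only strong lithiation director present when excess amide base is used in step 7.
Remark on numbering and stereochemistry: isoflavone numbering (O1, C2 to C8a, primed numbers for ring B) is used for all intermediates; the target has no stereocentre, and intermediates with stereocentres at C3 and C4 are carried as racemic diastereomer mixtures.

**Step 1**
Reactants: 1 3-hydroxy-4,5-dimethoxybenzaldehyde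
Product: 2 3-(benzyloxy)-4,5-dimethoxybenzaldehyde
Conditions: BnBr, K2CO3, DMF, rt
Reagents that add atoms: benzyl bromide, BrCc1ccccc1
Why: Williamson ether synthesis of a phenoxide with benzyl bromide; the benzyl ether survives the acidic methanolysis of step 3 and, unlike an acetal, does not direct lithiation on ring B in step 7.

**Step 2**
Reactants: 2 3-(benzyloxy)-4,5-dimethoxybenzaldehyde
Product: 3 1-(benzyloxy)-2,3-dimethoxy-5-[2-(methanesulfinyl)-2-(methylsulfanyl)ethenyl]benzene
Conditions: CH3S(O)CH2SCH3 (FAMSO), Triton B (benzyltrimethylammonium hydroxide, cat.), THF, reflux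
Reagents that add atoms: methyl (methylsulfanyl)methyl sulfoxide, CSCS(C)=O
Why: Knoevenagel-type condensation of the doubly sulfur-stabilised carbanion of the sulfoxide reagent with a non-enolisable aryl aldehyde, driven by loss of water; alkene geometry and sulfur configuration are irrelevant because both vanish in step 3.

**Step 3**
Reactants: 3 1-(benzyloxy)-2,3-dimethoxy-5-[2-(methanesulfinyl)-2-(methylsulfanyl)ethenyl]benzene
Product: 4 methyl 2-[3-(benzyloxy)-4,5-dimethoxyphenyl]acetate
Conditions: anhydrous HCl (3 M in MeOH), rt → 50 °C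
Reagents that add atoms: methanol, CO
Why: Acid-promoted methanolysis of a ketene dithioacetal monoxide (second half of the sulfoxide-based one-carbon homologation of aryl aldehydes to arylacetates): C-protonation gives a sulfur-stabilised cation, methanol adds, and both sulfur groups leave together as dimethyl disulfide, while benzyl and methyl ethers are inert to HCl in methanol.

**Step 4**
Reactants: 5 5-bromovanillin (3-bromo-4-hydroxy-5-methoxybenzaldehyde)
Product: 6 3-bromo-5-methoxy-4-(methoxymethoxy)benzaldehyde
Conditions: MOMCl, K2CO3, acetone, 0 °C → rt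
Reagents that add atoms: chloromethyl methyl ether, COCCl
Why: Williamson-type O-alkylation of an acidic phenol (para formyl, ortho bromo) with chloromethyl methyl ether; the acetal is wanted at C7 because it later stabilises the C8 anion by induction and chelation.

**Step 5**
Reactants: 4 methyl 2-[3-(benzyloxy)-4,5-dimethoxyphenyl]acetate; 6 3-bromo-5-methoxy-4-(methoxymethoxy)benzaldehyde
Product: 8 methyl 2-[3-(benzyloxy)-4,5-dimethoxyphenyl]-3-[3-bromo-5-methoxy-4-(methoxymethoxy)phenyl]-3-hydroxypropanoate (racemic syn/anti mixture), via lithium enolate 7 (not isolated)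
Conditions: lithium diisopropylamide (LDA, 1.05 equiv), THF, −78 °C; then 6, −78 °C; AcOH quench at −78 °C
Reagents that add atoms: none
Why: Aldol addition of a lithium ester enolate to a non-enolisable aldehyde at −78 °C with a cold acidic quench that forestalls retro-aldol and dehydration; the two new stereocentres (later C3 and C4) form without control as a syn/anti mixture of racemates, which is accepted because C4 is oxidised in step 9 and C3 becomes trigonal in step 10.

**Step 6**
Reactants: 8 methyl 2-[3-(benzyloxy)-4,5-dimethoxyphenyl]-3-[3-bromo-5-methoxy-4-(methoxymethoxy)phenyl]-3-hydroxypropanoate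
Product: 9 2-[3-(benzyloxy)-4,5-dimethoxyphenyl]-1-[3-bromo-5-methoxy-4-(methoxymethoxy)phenyl]propane-1,3-diol (racemic syn/anti mixture)
Conditions: LiBH4, THF, 0 °C → rt
Reagents that add atoms: none
Why: Hydroxyl-assisted reduction of the ester with LiBH4, a hydride that leaves the aryl bromide, the acetal and the benzyl ether untouched; no stereocentre is affected.

**Step 7**
Reactants: 9 2-[3-(benzyloxy)-4,5-dimethoxyphenyl]-1-[3-bromo-5-methoxy-4-(methoxymethoxy)phenyl]propane-1,3-diol
Product: 13 3-[3-(benzyloxy)-4,5-dimethoxyphenyl]-6-methoxy-7-(methoxymethoxy)chromane-4,8-diol (racemic cis/trans mixture), via aryne 10 (not isolated), via aryllithium 11 (not isolated), via arylboronate 12 (not isolated)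
Conditions: lithium 2,2,6,6-tetramethylpiperidide (LiTMP, 3.5 equiv), THF (0.02 M), −78 → 0 °C; B(OMe)3, −78 °C → rt; AcOH, 30% H2O2, 0 °C → rt
Reagents that add atoms: hydrogen peroxide, OO
Why: Proposed new method: LiTMP first makes the dilithium dialkoxide, the benzylic alkoxide then steers a further equivalent to C8a–H, the only hydrogen ortho to bromine, and loss of LiBr gives the one possible aryne 10; the primary alkoxide adds to C8a to leave aryllithium 11 at C8, which B(OMe)3 converts into boronate 12 and peroxide into the phenol at the same carbon. The closest known reaction types are chroman closures in which a tethered alkoxide captures a base-generated aryne and aryne cyclisations of tethered nucleophiles whose aryllithium is then quenched with an external electrophile; joining an O-cyclisation to a borylation–oxidation on a polyoxygenated aryne has no direct precedent. Ring C closes by 6-exo-dig attack of the alkoxide oxygen on the in-plane orbital at C8a. No stereocentre is formed, and C3 and C4 pass through unchanged as the diastereomer mixture. The regioselectivity needed (oxygen at C8a, lithium at C8) is fixed by the tether, since attack at C8 would demand a meta-bridged ring and the benzylic alkoxide could only form a four-membered ring, and by the C7 MOM oxygen, which polarises the aryne toward negative charge at C8 and chelates the lithium there. Ring B should be spared because its oxygens are plain ethers, so C8–H of the cyclised product, flanked by O1 and the MOM ether, is the most acidic aryl position and holds the lithium while only a small excess of base is present and the borate is added at −78 °C.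

**Step 8**
Reactants: 13 3-[3-(benzyloxy)-4,5-dimethoxyphenyl]-6-methoxy-7-(methoxymethoxy)chromane-4,8-diol
Product: 14 3-[3-(benzyloxy)-4,5-dimethoxyphenyl]-6-methoxy-7,8-bis(methoxymethoxy)chroman-4-ol (racemic cis/trans mixture)
Conditions: MOMCl (1.2 equiv), K2CO3, acetone, rt
Reagents that add atoms: chloromethyl methyl ether, COCCl
Why: Chemoselective Williamson-type alkylation: K2CO3 ionises only the phenol, so chloromethyl methyl ether caps O8 and the secondary benzylic alcohol stays free for step 9.

**Step 9**
Reactants: 14 3-[3-(benzyloxy)-4,5-dimethoxyphenyl]-6-methoxy-7,8-bis(methoxymethoxy)chroman-4-ol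
Product: 15 3-[3-(benzyloxy)-4,5-dimethoxyphenyl]-6-methoxy-7,8-bis(methoxymethoxy)chroman-4-one (racemic)
Conditions: Dess–Martin periodinane, CH2Cl2, 0 °C → rt
Reagents that add atoms: none
Why: Dess–Martin oxidation of the secondary benzylic alcohol under mild, nearly neutral conditions that spare the acetals and the benzyl ether; C4 becomes trigonal, so both diastereomers converge on one racemic isoflavanone.

**Step 10**
Reactants: 15 3-[3-(benzyloxy)-4,5-dimethoxyphenyl]-6-methoxy-7,8-bis(methoxymethoxy)chroman-4-one
Product: 16 3-[3-(benzyloxy)-4,5-dimethoxyphenyl]-6-methoxy-7,8-bis(methoxymethoxy)-4H-chromen-4-one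
Conditions: DDQ (2 equiv), 1,4-dioxane, 100 °C
Reagents that add atoms: none
Why: DDQ dehydrogenation of an isoflavanone to an isoflavone (hydride abstraction at C2 assisted by O1, then loss of the acidic C3 proton), which removes the last stereocentre and gives a chromone that is too electron-poor to be oxidised further.

**Step 11**
Reactants: 16 3-[3-(benzyloxy)-4,5-dimethoxyphenyl]-6-methoxy-7,8-bis(methoxymethoxy)-4H-chromen-4-one
Product: 18 7,8-dihydroxy-3-(3-hydroxy-4,5-dimethoxyphenyl)-6-methoxy-4H-chromen-4-one, via phenol 17 (not isolated)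
Conditions: H2 (1 atm), 10% Pd/C, EtOAc–MeOH, rt; filter; then HCl (3 M in MeOH), 50 °C
Reagents that add atoms: none
Why: Hydrogenolysis of the aryl benzyl ether over Pd/C, then acid-catalysed transfer of both methoxymethyl groups to methanol; the C2–C3 double bond is part of a vinylogous ester and should not be hydrogenated at 1 atm and rt during the short time the debenzylation needs.

**Compound list**
1 | 3-hydroxy-4,5-dimethoxybenzaldehyde | COc1cc(C=O)cc(O)c1OC | starting material
2 | 3-(benzyloxy)-4,5-dimethoxybenzaldehyde | COc1cc(C=O)cc(OCc2ccccc2)c1OC | intermediate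
3 | 1-(benzyloxy)-2,3-dimethoxy-5-[2-(methanesulfinyl)-2-(methylsulfanyl)ethenyl]benzene (alkene geometry as formed, racemic at sulfur) | COc1cc(C=C(SC)S(C)=O)cc(OCc2ccccc2)c1OC | intermediate
4 | methyl 2-[3-(benzyloxy)-4,5-dimethoxyphenyl]acetate | COC(=O)Cc1cc(OCc2ccccc2)c(OC)c(OC)c1 | intermediate
5 | 5-bromovanillin (3-bromo-4-hydroxy-5-methoxybenzaldehyde) | COc1cc(C=O)cc(Br)c1O | starting material
6 | 3-bromo-5-methoxy-4-(methoxymethoxy)benzaldehyde | COCOc1c(Br)cc(C=O)cc1OC | intermediate
7 | lithium enolate of 4 (lithium 2-[3-(benzyloxy)-4,5-dimethoxyphenyl]-1-methoxyethen-1-olate, geometry not controlled) | COC(O[Li])=Cc1cc(OCc2ccccc2)c(OC)c(OC)c1 | intermediate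
8 | methyl 2-[3-(benzyloxy)-4,5-dimethoxyphenyl]-3-[3-bromo-5-methoxy-4-(methoxymethoxy)phenyl]-3-hydroxypropanoate (racemic syn/anti mixture) | COC(=O)C(c1cc(OCc2ccccc2)c(OC)c(OC)c1)C(O)c1cc(Br)c(OCOC)c(OC)c1 | intermediate
9 | 2-[3-(benzyloxy)-4,5-dimethoxyphenyl]-1-[3-bromo-5-methoxy-4-(methoxymethoxy)phenyl]propane-1,3-diol (racemic syn/anti mixture) | OCC(c1cc(OCc2ccccc2)c(OC)c(OC)c1)C(O)c1cc(Br)c(OCOC)c(OC)c1 | intermediate
10 | dilithium 2-[3-(benzyloxy)-4,5-dimethoxyphenyl]-1-[2,3-didehydro-5-methoxy-4-(methoxymethoxy)phenyl]propane-1,3-diolate (aryne across C8–C8a, diastereomer mixture) | [Li]OCC(c1cc(OCc2ccccc2)c(OC)c(OC)c1)C(O[Li])C1=CC(OC)=C(OCOC)C#C1 | intermediate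
11 | lithium 3-[3-(benzyloxy)-4,5-dimethoxyphenyl]-8-lithio-6-methoxy-7-(methoxymethoxy)chroman-4-olate (diastereomer mixture) | COc1cc2C(O[Li])C(c3cc(OCc4ccccc4)c(OC)c(OC)c3)COc2c([Li])c1OCOC | intermediate
12 | lithium 3-[3-(benzyloxy)-4,5-dimethoxyphenyl]-8-(dimethoxyboranyl)-6-methoxy-7-(methoxymethoxy)chroman-4-olate (diastereomer mixture) | COc1cc2C(O[Li])C(c3cc(OCc4ccccc4)c(OC)c(OC)c3)COc2c(B(OC)OC)c1OCOC | intermediate
13 | 3-[3-(benzyloxy)-4,5-dimethoxyphenyl]-6-methoxy-7-(methoxymethoxy)chromane-4,8-diol (racemic cis/trans mixture) | COc1cc2C(O)C(c3cc(OCc4ccccc4)c(OC)c(OC)c3)COc2c(O)c1OCOC | intermediate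
14 | 3-[3-(benzyloxy)-4,5-dimethoxyphenyl]-6-methoxy-7,8-bis(methoxymethoxy)chroman-4-ol (racemic cis/trans mixture) | COc1cc2C(O)C(c3cc(OCc4ccccc4)c(OC)c(OC)c3)COc2c(OCOC)c1OCOC | intermediate
15 | 3-[3-(benzyloxy)-4,5-dimethoxyphenyl]-6-methoxy-7,8-bis(methoxymethoxy)chroman-4-one (racemic at C3) | COc1cc2C(=O)C(c3cc(OCc4ccccc4)c(OC)c(OC)c3)COc2c(OCOC)c1OCOC | intermediate
16 | 3-[3-(benzyloxy)-4,5-dimethoxyphenyl]-6-methoxy-7,8-bis(methoxymethoxy)-4H-chromen-4-one | COc1cc2c(=O)c(-c3cc(OCc4ccccc4)c(OC)c(OC)c3)coc2c(OCOC)c1OCOC | intermediate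
17 | 3-(3-hydroxy-4,5-dimethoxyphenyl)-6-methoxy-7,8-bis(methoxymethoxy)-4H-chromen-4-one | COc1cc2c(=O)c(-c3cc(O)c(OC)c(OC)c3)coc2c(OCOC)c1OCOC | intermediate
18 | 7,8-dihydroxy-3-(3-hydroxy-4,5-dimethoxyphenyl)-6-methoxy-4H-chromen-4-one (no stereocentre) | COc1cc2c(=O)c(-c3cc(O)c(OC)c(OC)c3)coc2c(O)c1O | target

**Step count**
Total steps: 11.
Longest linear sequence: 10 steps (from compound 1 through steps 1, 2, 3, 5, 6, 7, 8, 9, 10 and 11).

**Steps most likely to fail**

Step 7 (aryne cyclisation with C8 oxygenation). Deprotonation at the crowded C8a–H may be too slow. Amide addition to the aryne, hydride transfer from the alkoxide carbon, or protonation of the C8 anion before borylation could then outrun ring closure and oxygenation. The fallback makes the two C–O bonds one after the other by known reactions; it sets out from ester 4 and comes back at 13. Commercial 2-bromo-4-hydroxy-5-methoxybenzaldehyde (6-bromovanillin) is protected with MOMCl and K2CO3 in acetone to give 2-bromo-5-methoxy-4-(methoxymethoxy)benzaldehyde F1. Aldol addition of enolate 7 (from 4 and LDA, THF, −78 °C) to it should give methyl 2-[3-(benzyloxy)-4,5-dimethoxyphenyl]-3-[2-bromo-5-methoxy-4-(methoxymethoxy)phenyl]-3-hydroxypropanoate F2. LiBH4 in THF reduces this to 2-[3-(benzyloxy)-4,5-dimethoxyphenyl]-1-[2-bromo-5-methoxy-4-(methoxymethoxy)phenyl]propane-1,3-diol F3, in which the bromine sits on C8a. An intramolecular Ullmann etherification (CuI, 3,4,7,8-tetramethyl-1,10-phenanthroline, Cs2CO3, toluene, 110 °C) closes ring C to 3-[3-(benzyloxy)-4,5-dimethoxyphenyl]-6-methoxy-7-(methoxymethoxy)chroman-4-ol F4. The secondary alkoxide cannot compete because it could only form a four-membered ring. Directed ortho-metalation at C8–H, which lies between O1 and the MOM ether (n-BuLi, 2.2 equiv, TMEDA, THF, −78 → −20 °C), then B(OMe)3 and AcOH/H2O2, should give 13.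

Step 10 (DDQ dehydrogenation). The dehydrogenation may stall, or the quinone may attack the electron-rich ring B and its benzylic ether at the temperature required. The fallback sets out from 15 and comes back at 16. Enolisation at C3, the only enolisable position, with LiN(SiMe3)2 and TMSCl in THF at −78 °C gives 3-[3-(benzyloxy)-4,5-dimethoxyphenyl]-6-methoxy-7,8-bis(methoxymethoxy)-4-(trimethylsilyloxy)-2H-chromene F5. Saegusa–Ito oxidation with Pd(OAc)2 in MeCN at rt then forms the C2–C3 double bond by β-hydride elimination from C2 and delivers 16.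

Step 5 (ester aldol). Retro-aldol cleavage or dehydration of the lithium aldolate to the stilbene ester may erode the addition during reaction or quench. The fallback sets out from 4 and comes back at 9, so that step 6 is not needed. Saponification (LiOH, THF–H2O) gives 2-[3-(benzyloxy)-4,5-dimethoxyphenyl]acetic acid F6. Its magnesium enediolate (i-PrMgCl, 2.1 equiv, THF, 0 °C) adds to aldehyde 6 in an Ivanov reaction through a chelated chair transition state. The magnesium chelate holds the adduct, 2-[3-(benzyloxy)-4,5-dimethoxyphenyl]-3-[3-bromo-5-methoxy-4-(methoxymethoxy)phenyl]-3-hydroxypropanoic acid F7 (mainly anti, configuration irrelevant). Reduction of the acid with BH3·THF at 0 °C → rt, which tolerates the aryl bromide and the ethers, gives diol 9.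

**Further compounds**
F1 | step 7 | 2-bromo-5-methoxy-4-(methoxymethoxy)benzaldehyde | O=Cc1cc(OC)c(OCOC)cc1Br
F2 | step 7 | methyl 2-[3-(benzyloxy)-4,5-dimethoxyphenyl]-3-[2-bromo-5-methoxy-4-(methoxymethoxy)phenyl]-3-hydroxypropanoate (racemic syn/anti mixture) | COC(=O)C(c1cc(OCc2ccccc2)c(OC)c(OC)c1)C(O)c1cc(OC)c(OCOC)cc1Br
F3 | step 7 | 2-[3-(benzyloxy)-4,5-dimethoxyphenyl]-1-[2-bromo-5-methoxy-4-(methoxymethoxy)phenyl]propane-1,3-diol (racemic syn/anti mixture) | OCC(c1cc(OCc2ccccc2)c(OC)c(OC)c1)C(O)c1cc(OC)c(OCOC)cc1Br
F4 | step 7 | 3-[3-(benzyloxy)-4,5-dimethoxyphenyl]-6-methoxy-7-(methoxymethoxy)chroman-4-ol (racemic cis/trans mixture) | COc1cc2C(O)C(c3cc(OCc4ccccc4)c(OC)c(OC)c3)COc2cc1OCOC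
F5 | step 10 | 3-[3-(benzyloxy)-4,5-dimethoxyphenyl]-6-methoxy-7,8-bis(methoxymethoxy)-4-(trimethylsilyloxy)-2H-chromene | COc1cc2C(O[Si](C)(C)C)=C(c3cc(OCc4ccccc4)c(OC)c(OC)c3)COc2c(OCOC)c1OCOC
F6 | step 5 | 2-[3-(benzyloxy)-4,5-dimethoxyphenyl]acetic acid | OC(=O)Cc1cc(OCc2ccccc2)c(OC)c(OC)c1
F7 | step 5 | 2-[3-(benzyloxy)-4,5-dimethoxyphenyl]-3-[3-bromo-5-methoxy-4-(methoxymethoxy)phenyl]-3-hydroxypropanoic acid (racemic, mainly anti) | OC(=O)C(c1cc(OCc2ccccc2)c(OC)c(OC)c1)C(O)c1cc(Br)c(OCOC)c(OC)c1
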